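Count the electrophile left, not the target made.

all flasks: electrophile 0.11 M
- delta: nucleophile 1.1 equiv; run made earlier
- alpha: nucleophile 2.5 equiv; run made earlier
- south-east: nucleophile 1.00 equiv; time 10 d
- east: nucleophile 1.50 equiv; time 10 d
- north: nucleophile 2.20 equiv; time 10 d

- delta (time / d: electrophile / %, target / %): 0.833: 70, 21; 2.50: 48, 32; 5.00: 34, 32; 8.00: 24, 27
- alpha (time / d: electrophile / %, target / %): 0.625: 60, 40; 1.25: 35, 52; 3.00: 14, 61; 8.00: 4, 66

(readings scatter by 2 percentage points)

* part of the electrophile that has reacted at the end, south-east
* part of the electrophile that has reacted at the end, east
* part of the electrophile that has reacted at the end, north
* what raising the equivalents of nucleophile from its lowest to its highest value here does to the part of the electrophile that has reacted (changes below 5 percentage points count as none) (it rises / it falls / no change)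

- percentages count the electrophile that a species holds: one side product counts as two
- the earlier runs were read with a standard deviation of 2 percentage points
- steps thought possible: electrophile + nucleophile -> acid set free + target; nucleophile + acid set free <-> protonated nucleophile; target -> over-reaction product; electrophile + target -> side product

The recipes differ in nucleophile, so we first ask what a substitution costs. Electrophile and nucleophile give target and acid set free, and that acid can bind a second nucleophile as protonated nucleophile, so we reckon 2 equiv per substitution. In south-east this makes nucleophile the limiting reagent of substitution, and 50.0% is the floor: our estimate of the fraction of electrophile left over once substitution has used the nucleophile at that price. East has a floor of 25.0%, and north has none, so we expect a rise.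

But a floor counts substitution and no other way of using electrophile. The delta run, with a floor of 45.0%, reads 24% at 8.00 d, which is 21 percentage points under it, and 49.0% of its charge is neither electrophile nor target. So we let electrophile + target give side product, a step that needs no nucleophile. Carrying delta's gap, read at 8.00 d, unchanged to south-east at 10 d, we commit as a rough estimate of our own to about 71.0% reacted.

The forecast gives 74%, 91% and 96%, with the trend it rises, holding that “each substitution costs about 2 equiv”. For south-east it stands 3 points above our figure.

The flasks give 74.6%, 91.7% and 98.9%: it rises, by 24 points.

    electrophile + nucleophile → acid set free + target (k = 0.00252 M⁻¹ min⁻¹)
    nucleophile + acid set free ⇌ protonated nucleophile, settled at all times (K = 65000 M⁻¹)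
    target → over-reaction product (k = 1.23 × 10⁻⁶ min⁻¹)
    electrophile + target → side product (k = 0.00152 M⁻¹ min⁻¹)

At 10.0 d south-east holds 25.4% electrophile, under its floor of 50.0%, with 3.0% of its nucleophile free, and substitution uses electrophile at 0.22 of the rate of the step to side product. A neighbour of south-east, the same flask but with 0.066 M electrophile, has the same equivalents and so the same floor, and it ends with 37.8% side product and 35% electrophile, again under 50.0%.

(The runs were computed on assumed constants, and the scatter is random.)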